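**Strategy**

The lactone ring (O1, C12, C11, C7, C6; germacrane numbering) is closed with carbon dioxide as the source of C12 and O1. The step exploits that C11 is a vinylic carbon and C6 an allylic carbon next to the C4=C5 alkene: the precursor is an open-chain 2-iodoalkene with an allylic chloride of inverted configuration at C6. In one flask, iodine–lithium exchange, capture of CO2 and 5-exo-tet displacement of chloride by the carboxylate form the C11–C12 and O1–C6 bonds and set C6. A titanium aldol (C6, C7) and an alkoxyallylboration (C8, C9) build the precursor; ring-closing metathesis and two acylations follow.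

Key step: step 13

Remark: germacrane numbering is used for the skeleton atoms. C1–C10 are the ring carbons, with alkenes C1=C10 and C4=C5 and carbinol carbons C6, C8 and C9. C7 is the ring-fusion carbon, C11=C13 the exocyclic alkene, C12 the lactone carbonyl and O1 the lactone ring oxygen. Compounds 1, 5, 7, 13 and 28 are taken as commercial.

**Route**

Step 1
Reactants: 1 hex-5-en-1-yne
Product: 3 (2E)-3-methylhepta-2,6-dien-1-ol, via alkenylalane 2 (not isolated)
Conditions: AlMe3, Cp2ZrCl2 (cat.), CH2Cl2, 0 → 25 °C; then n-BuLi, THF, −78 °C; (CH2O)n, −78 → 25 °C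
Reagents that add atoms: trimethylaluminium C[Al](C)C; paraformaldehyde (as formaldehyde) C=O
Why: Negishi carboalumination adds methyl and aluminium syn across the alkyne with aluminium at the terminus, so trapping of the alanate with formaldehyde should give only the E trisubstituted allylic alcohol while the remote terminal alkene is left alone.

Step 2
Reactants: 3 (2E)-3-methylhepta-2,6-dien-1-ol
Product: 4 (2E)-3-methylhepta-2,6-dienal
Conditions: MnO2, CH2Cl2, 25 °C
Reagents that add atoms: none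
Why: Allylic oxidation with MnO2 stops at the enal and should not isomerise the E alkene.

Step 3
Reactants: 5 but-3-ynoic acid
Product: 6 3-iodobut-3-enoic acid
Conditions: HI (57 % in water), 25 °C, dark
Reagents that add atoms: hydrogen iodide I
Why: Markovnikov hydroiodination of the terminal alkyne places iodide on the internal carbon and gives the 2-iodoalkene that later becomes C11=C13.

Step 4
Reactants: 6 3-iodobut-3-enoic acid; 7 (4S)-4-benzyl-1,3-thiazolidine-2-thione
Product: 8 1-[(4S)-4-benzyl-2-sulfanylidene-1,3-thiazolidin-3-yl]-3-iodobut-3-en-1-one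
Conditions: EDC·HCl, DMAP (cat.), CH2Cl2, 0 °C
Reagents that add atoms: none
Why: Carbodiimide N-acylation of the auxiliary at low temperature should keep the β,γ-unsaturation in place.

Step 5
Reactants: 8 N-acylthiazolidinethione; 4 (2E)-3-methylhepta-2,6-dienal
Product: 10 (2S,3R,4E)-1-[(4S)-4-benzyl-2-sulfanylidene-1,3-thiazolidin-3-yl]-3-hydroxy-2-(1-iodoethenyl)-5-methylnona-4,8-dien-1-one, via titanium enolate 9 (not isolated)
Conditions: TiCl4, iPr2NEt, N-methylpyrrolidinone, CH2Cl2, 0 °C; then 4, −78 → 0 °C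
Reagents that add atoms: none
Why: Titanium-enolate aldol of an N-acylthiazolidinethione: the Z enolate reacts through a non-chelated chair Zimmerman–Traxler transition state on the face away from the benzyl group (Evans-syn sense), which sets C7 (S) and C6 (R, 6α-OH) together.

Step 6
Reactants: 10 aldol adduct
Product: 11 (2S,3R,4E)-1-[(4S)-4-benzyl-2-sulfanylidene-1,3-thiazolidin-3-yl]-2-(1-iodoethenyl)-5-methyl-3-[(triethylsilyl)oxy]nona-4,8-dien-1-one
Conditions: Et3SiOTf, 2,6-lutidine, CH2Cl2, −78 °C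
Reagents that add atoms: triethylsilyl trifluoromethanesulfonate CC[Si](CC)(CC)OS(=O)(=O)C(F)(F)F
Why: Silylation blocks retro-aldol cleavage and gives a C6 protecting group that can later be removed in the presence of a TBS ether.

Step 7
Reactants: 11 silyl ether
Product: 12 (2S,3R,4E)-2-(1-iodoethenyl)-5-methyl-3-[(triethylsilyl)oxy]nona-4,8-dienal
Conditions: iBu2AlH, CH2Cl2, −78 °C; aqueous Rochelle salt
Reagents that add atoms: none
Why: N-Acylthiazolidinethiones are reduced directly to aldehydes because the tetrahedral aluminate survives at −78 °C; the aldehyde (C8) is used at once to avoid epimerisation at C7.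

Step 8
Reactants: 13 2-methylprop-2-en-1-ol
Product: 14 3-(methoxymethoxy)-2-methylprop-1-ene
Conditions: MOMCl, iPr2NEt, CH2Cl2, 0 → 25 °C
Reagents that add atoms: chloromethyl methyl ether COCCl
Why: O-Alkylation of the primary allylic alcohol gives the ether needed for α-lithiation.

Step 9
Reactants: 12 aldehyde; 14 3-(methoxymethoxy)-2-methylprop-1-ene
Product: 17 (3R,4R,5R,6R,7E)-5-(1-iodoethenyl)-3-(methoxymethoxy)-2,8-dimethyl-6-[(triethylsilyl)oxy]dodeca-1,7,11-trien-4-ol, via lithiated ether 15 (not isolated), via allylborane 16 (not isolated)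
Conditions: 14, s-BuLi, THF, −78 °C; (−)-Ipc2BOMe; BF3·OEt2; then 12, −78 °C; NaOH, H2O2, 0 °C
Reagents that add atoms: none
Why: Alkoxyallylboration with a diisopinocampheylborane: the (Z)-γ-alkoxyallyl unit reacts through a chair transition state to give the syn C8-OH/C9-OMOM pair, the isopinocampheyl groups (from (+)-α-pinene) direct attack to the Si face of the aldehyde (C8 R, C9 R), and the isopropenyl group for the ring closure arrives in the same step.

Step 10
Reactants: 17 homoallylic alcohol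
Product: 18 (5E,7R,8S,9R,10R)-9-[(tert-butyldimethylsilyl)oxy]-8-(1-iodoethenyl)-10-(methoxymethoxy)-5,11-dimethyl-7-[(triethylsilyl)oxy]dodeca-1,5,11-triene
Conditions: tBuMe2SiOTf, 2,6-lutidine, CH2Cl2, 0 °C
Reagents that add atoms: tert-butyldimethylsilyl trifluoromethanesulfonate CC(C)(C)[Si](C)(C)OS(=O)(=O)C(F)(F)F
Why: The reactive silyl triflate protects the hindered C8 hydroxyl with a group that survives the organolithium step and differs in lability from the C6 triethylsilyl ether.

Step 11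
Reactants: 18 bis-silyl ether
Product: 19 (3R,4R,5S,6R,7E)-4-[(tert-butyldimethylsilyl)oxy]-5-(1-iodoethenyl)-3-(methoxymethoxy)-2,8-dimethyldodeca-1,7,11-trien-6-ol
Conditions: pyridinium p-toluenesulfonate (cat.), MeOH–CH2Cl2, 0 °C
Reagents that add atoms: none
Why: Mild acid methanolysis removes the triethylsilyl ether much faster than the TBS ether or the MOM acetal and frees only the C6 hydroxyl.

Step 12
Reactants: 19 allylic alcohol
Product: 20 (5E,7S,8R,9R,10R)-9-[(tert-butyldimethylsilyl)oxy]-7-chloro-8-(1-iodoethenyl)-10-(methoxymethoxy)-5,11-dimethyldodeca-1,5,11-triene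
Conditions: PPh3, hexachloroacetone, CH2Cl2, 0 °C; used crude
Reagents that add atoms: hexachloroacetone ClC(Cl)(Cl)C(=O)C(Cl)(Cl)Cl
Why: Appel-type chlorination under neutral conditions: chloride displaces the alkoxyphosphonium group by SN2, which inverts C6 (R to S) without allylic transposition.

Step 13
Reactants: 20 allylic chloride
Product: 23 (4S,5R)-4-[(1R,2R)-1-[(tert-butyldimethylsilyl)oxy]-2-(methoxymethoxy)-3-methylbut-3-en-1-yl]-3-methylidene-5-[(1E)-2-methylhexa-1,5-dien-1-yl]oxolan-2-one, via alkenyllithium 21 (not isolated), via lithium carboxylate 22 (not isolated)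
Conditions: t-BuLi (2.1 equiv), Et2O–THF–pentane, −100 °C; CO2 (gas), −100 → −78 °C; then DMPU, → 40 °C
Reagents that add atoms: carbon dioxide O=C=O
Why: Iodine–lithium exchange at −100 °C should outrun any attack of t-BuLi on the secondary chloride, the alkenyllithium 21 adds to CO2 to form the C11–C12 bond, and on warming the lithium carboxylate 22 displaces the allylic chloride to form the O1–C6 bond. The closest known reaction types are the Parham-type halogen–lithium exchange in the presence of an alkyl chloride, the carboxylation of 1-alkenyllithiums to 2-substituted acrylic acids and the O-alkylation of carboxylates by allylic halides. The lactone ring closes in the 5-exo-tet mode. The only stereocentre touched is C6, set by SN2 inversion of the (S)-chloride, so the double inversion from alcohol 19 places O1 trans to C8 on the new ring; C7, C8 and C9 are spectators. The step needs chemoselectivity (exchange before substitution, and CO2 capture before three-membered ring closure of 21 onto C6 or migration of the C8 silyl group to carbon, both disfavoured by the in-plane sp2 carbanion and the short time at −100 °C). It also needs site selectivity for C6 over the SN2′ terminus C4, which the five- against seven-membered ring size and the E geometry of C4=C5 secure.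

Step 14
Reactants: 23 open-chain lactone
Product: 24 (3aS,4R,5R,6Z,10E,11aR)-4-[(tert-butyldimethylsilyl)oxy]-5-(methoxymethoxy)-6,10-dimethyl-3-methylidene-3a,4,5,8,9,11a-hexahydrocyclodeca[b]furan-2(3H)-one
Conditions: RuCl2(H2IMes)(=CH–C6H4–2-OiPr) (second-generation Hoveyda–Grubbs catalyst, 10 mol %), toluene (1 mM), 80 °C, argon sparge
Reagents that add atoms: none
Why: Ring-closing metathesis between the terminal vinyl group and the isopropenyl group, driven by loss of ethene, should close the ten-membered ring as the Z (ring-cis) C1=C10 alkene, the less strained partner of the E C4=C5 alkene; the electron-poor methylene lactone is a poor metathesis partner.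

Step 15
Reactants: 24 macrocyclic lactone
Product: 25 (3aS,4R,5R,6Z,10E,11aR)-4-[(tert-butyldimethylsilyl)oxy]-5-hydroxy-6,10-dimethyl-3-methylidene-3a,4,5,8,9,11a-hexahydrocyclodeca[b]furan-2(3H)-one
Conditions: Me2BBr, CH2Cl2, −78 °C; then NaHCO3, THF–H2O
Reagents that add atoms: none
Why: Bromodimethylborane cleaves the MOM acetal at its O–CH2 bond at −78 °C without protic acid or thiol, which spares the silyl ether, the acid-sensitive 1,5-diene and the methylene lactone.

Step 16
Reactants: 25 C9 alcohol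
Product: 26 (3aS,4R,5R,6Z,10E,11aR)-4-[(tert-butyldimethylsilyl)oxy]-6,10-dimethyl-3-methylidene-2-oxo-2,3,3a,4,5,8,9,11a-octahydrocyclodeca[b]furan-5-yl acetate
Conditions: Ac2O, pyridine, DMAP (cat.), CH2Cl2, 0 → 25 °C
Reagents that add atoms: acetic anhydride CC(=O)OC(C)=O
Why: DMAP-catalysed acetylation of the only free hydroxyl installs the C9 acetate.

Step 17
Reactants: 26 acetate
Product: 27 (3aR,4R,5R,6Z,10E,11aR)-4-hydroxy-6,10-dimethyl-3-methylidene-2-oxo-2,3,3a,4,5,8,9,11a-octahydrocyclodeca[b]furan-5-yl acetate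
Conditions: HF·pyridine, pyridine, THF, 0 → 25 °C
Reagents that add atoms: none
Why: Buffered HF removes the hindered C8 silyl ether under weakly acidic conditions, which should avoid acetyl migration from O9 and conjugate addition to the methylene lactone.

Step 18
Reactants: 28 methyl (2Z)-2-methylbut-2-enoate (methyl angelate)
Product: 29 (2Z)-2-methylbut-2-en-1-ol
Conditions: iBu2AlH, CH2Cl2, −78 °C
Reagents that add atoms: none
Why: 1,2-Reduction of the enoate gives the allylic alcohol with the Z geometry retained.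

Step 19
Reactants: 29 (2Z)-2-methylbut-2-en-1-ol
Product: 30 [(2R,3S)-2,3-dimethyloxiran-2-yl]methanol
Conditions: Ti(OiPr)4 (cat.), D-(−)-diethyl tartrate (cat.), t-BuOOH, 4 Å molecular sieves, CH2Cl2, −20 °C
Reagents that add atoms: tert-butyl hydroperoxide CC(C)(C)OO
Why: Sharpless asymmetric epoxidation: the D-tartrate titanium complex delivers oxygen to the alkene face that gives the (2R,3S) epoxide, and the cis relation of CH2OH and the C3 methyl comes from the Z alkene.

Step 20
Reactants: 30 epoxy alcohol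
Product: 31 (2S,3S)-2,3-dimethyloxirane-2-carboxylic acid
Conditions: RuCl3·xH2O (cat.), NaIO4, CCl4–MeCN–H2O, 0 → 25 °C
Reagents that add atoms: water O
Why: Catalytic RuO4 oxidation takes the primary alcohol to the acid through the aldehyde hydrate and leaves the epoxide intact (the descriptor at C2 changes only through the priority rules).

Step 21
Reactants: 27 C8 alcohol; 31 (2S,3S)-2,3-dimethyloxirane-2-carboxylic acid
Product: 33 [(3aS,4R,5R,6Z,10E,11aR)-5-(acetyloxy)-6,10-dimethyl-3-methylidene-2-oxo-2,3,3a,4,5,8,9,11a-octahydrocyclodeca[b]furan-4-yl] (2S,3S)-2,3-dimethyloxirane-2-carboxylate, via mixed anhydride 32 (not isolated)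
Conditions: 31, 2,4,6-trichlorobenzoyl chloride, Et3N, THF, 0 °C; then 27, DMAP, toluene, 25 °C
Reagents that add atoms: none
Why: Yamaguchi esterification acylates the hindered secondary C8 hydroxyl with the α-quaternary epoxy acid without touching the stereocentres and should be faster than acetyl migration or translactonisation.

**Compound list**

1 | hex-5-en-1-yne | C#CCCC=C | starting material
2 | dimethyl[(1E)-2-methylhexa-1,5-dien-1-yl]alumane (not isolated) | C=CCC/C(C)=C/[Al](C)C | intermediate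
3 | (2E)-3-methylhepta-2,6-dien-1-ol | C=CCC/C(C)=C/CO | intermediate
4 | (2E)-3-methylhepta-2,6-dienal | C=CCC/C(C)=C/C=O | intermediate
5 | but-3-ynoic acid | C#CCC(=O)O | starting material
6 | 3-iodobut-3-enoic acid | C=C(I)CC(=O)O | intermediate
7 | (4S)-4-benzyl-1,3-thiazolidine-2-thione | S=C1N[C@@H](Cc2ccccc2)CS1 | starting material
8 | 1-[(4S)-4-benzyl-2-sulfanylidene-1,3-thiazolidin-3-yl]-3-iodobut-3-en-1-one | C=C(I)CC(=O)N1[C@@H](Cc2ccccc2)CSC1=S | intermediate
9 | trichlorotitanium (Z)-enolate of 8 (not isolated) | C=C(I)/C=C(\O[Ti](Cl)(Cl)Cl)N1[C@@H](Cc2ccccc2)CSC1=S | intermediate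
10 | (2S,3R,4E)-1-[(4S)-4-benzyl-2-sulfanylidene-1,3-thiazolidin-3-yl]-3-hydroxy-2-(1-iodoethenyl)-5-methylnona-4,8-dien-1-one | C=CCC/C(C)=C/[C@@H](O)[C@H](C(I)=C)C(=O)N1[C@@H](Cc2ccccc2)CSC1=S | intermediate
11 | (2S,3R,4E)-1-[(4S)-4-benzyl-2-sulfanylidene-1,3-thiazolidin-3-yl]-2-(1-iodoethenyl)-5-methyl-3-[(triethylsilyl)oxy]nona-4,8-dien-1-one | C=CCC/C(C)=C/[C@@H](O[Si](CC)(CC)CC)[C@H](C(I)=C)C(=O)N1[C@@H](Cc2ccccc2)CSC1=S | intermediate
12 | (2S,3R,4E)-2-(1-iodoethenyl)-5-methyl-3-[(triethylsilyl)oxy]nona-4,8-dienal | C=CCC/C(C)=C/[C@@H](O[Si](CC)(CC)CC)[C@H](C(I)=C)C=O | intermediate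
13 | 2-methylprop-2-en-1-ol | C=C(C)CO | starting material
14 | 3-(methoxymethoxy)-2-methylprop-1-ene | C=C(C)COCOC | intermediate
15 | [1-(methoxymethoxy)-2-methylprop-2-en-1-yl]lithium (not isolated) | [Li]C(OCOC)C(C)=C | intermediate
16 | [(2Z)-3-(methoxymethoxy)-2-methylprop-2-en-1-yl]bis[(1R,2S,3R,5R)-2,6,6-trimethylbicyclo[3.1.1]heptan-3-yl]borane (not isolated) | COCO/C=C(/C)CB([C@@H]1C[C@@H]2C[C@H]([C@H]1C)C2(C)C)[C@@H]1C[C@@H]2C[C@H]([C@H]1C)C2(C)C | intermediate
17 | (3R,4R,5R,6R,7E)-5-(1-iodoethenyl)-3-(methoxymethoxy)-2,8-dimethyl-6-[(triethylsilyl)oxy]dodeca-1,7,11-trien-4-ol | C=CCC/C(C)=C/[C@@H](O[Si](CC)(CC)CC)[C@H](C(I)=C)[C@@H](O)[C@H](OCOC)C(C)=C | intermediate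
18 | (5E,7R,8S,9R,10R)-9-[(tert-butyldimethylsilyl)oxy]-8-(1-iodoethenyl)-10-(methoxymethoxy)-5,11-dimethyl-7-[(triethylsilyl)oxy]dodeca-1,5,11-triene | C=CCC/C(C)=C/[C@@H](O[Si](CC)(CC)CC)[C@H](C(I)=C)[C@@H](O[Si](C)(C)C(C)(C)C)[C@H](OCOC)C(C)=C | intermediate
19 | (3R,4R,5S,6R,7E)-4-[(tert-butyldimethylsilyl)oxy]-5-(1-iodoethenyl)-3-(methoxymethoxy)-2,8-dimethyldodeca-1,7,11-trien-6-ol | C=CCC/C(C)=C/[C@@H](O)[C@H](C(I)=C)[C@@H](O[Si](C)(C)C(C)(C)C)[C@H](OCOC)C(C)=C | intermediate
20 | (5E,7S,8R,9R,10R)-9-[(tert-butyldimethylsilyl)oxy]-7-chloro-8-(1-iodoethenyl)-10-(methoxymethoxy)-5,11-dimethyldodeca-1,5,11-triene | C=CCC/C(C)=C/[C@H](Cl)[C@H](C(I)=C)[C@@H](O[Si](C)(C)C(C)(C)C)[C@H](OCOC)C(C)=C | intermediate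
21 | alkenyllithium: 20 with lithium in place of iodine (not isolated) | C=CCC/C(C)=C/[C@H](Cl)[C@H](C([Li])=C)[C@@H](O[Si](C)(C)C(C)(C)C)[C@H](OCOC)C(C)=C | intermediate
22 | lithium carboxylate: 20 with CO2Li in place of iodine (not isolated) | C=CCC/C(C)=C/[C@H](Cl)[C@H](C(=C)C(=O)[O-])[C@@H](O[Si](C)(C)C(C)(C)C)[C@H](OCOC)C(C)=C.[Li+] | intermediate
23 | (4S,5R)-4-[(1R,2R)-1-[(tert-butyldimethylsilyl)oxy]-2-(methoxymethoxy)-3-methylbut-3-en-1-yl]-3-methylidene-5-[(1E)-2-methylhexa-1,5-dien-1-yl]oxolan-2-one | C=CCC/C(C)=C/[C@H]1OC(=O)C(=C)[C@@H]1[C@@H](O[Si](C)(C)C(C)(C)C)[C@H](OCOC)C(C)=C | intermediate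
24 | (3aS,4R,5R,6Z,10E,11aR)-4-[(tert-butyldimethylsilyl)oxy]-5-(methoxymethoxy)-6,10-dimethyl-3-methylidene-3a,4,5,8,9,11a-hexahydrocyclodeca[b]furan-2(3H)-one | C=C1C(=O)O[C@@H]2/C=C(\C)CC/C=C(/C)[C@@H](OCOC)[C@H](O[Si](C)(C)C(C)(C)C)[C@@H]12 | intermediate
25 | (3aS,4R,5R,6Z,10E,11aR)-4-[(tert-butyldimethylsilyl)oxy]-5-hydroxy-6,10-dimethyl-3-methylidene-3a,4,5,8,9,11a-hexahydrocyclodeca[b]furan-2(3H)-one | C=C1C(=O)O[C@@H]2/C=C(\C)CC/C=C(/C)[C@@H](O)[C@H](O[Si](C)(C)C(C)(C)C)[C@@H]12 | intermediate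
26 | (3aS,4R,5R,6Z,10E,11aR)-4-[(tert-butyldimethylsilyl)oxy]-6,10-dimethyl-3-methylidene-2-oxo-2,3,3a,4,5,8,9,11a-octahydrocyclodeca[b]furan-5-yl acetate | C=C1C(=O)O[C@@H]2/C=C(\C)CC/C=C(/C)[C@@H](OC(C)=O)[C@H](O[Si](C)(C)C(C)(C)C)[C@@H]12 | intermediate
27 | (3aR,4R,5R,6Z,10E,11aR)-4-hydroxy-6,10-dimethyl-3-methylidene-2-oxo-2,3,3a,4,5,8,9,11a-octahydrocyclodeca[b]furan-5-yl acetate | C=C1C(=O)O[C@@H]2/C=C(\C)CC/C=C(/C)[C@@H](OC(C)=O)[C@H](O)[C@@H]12 | intermediate
28 | methyl (2Z)-2-methylbut-2-enoate | C/C=C(/C)C(=O)OC | starting material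
29 | (2Z)-2-methylbut-2-en-1-ol | C/C=C(/C)CO | intermediate
30 | [(2R,3S)-2,3-dimethyloxiran-2-yl]methanol | OC[C@@]1(C)O[C@H]1C | intermediate
31 | (2S,3S)-2,3-dimethyloxirane-2-carboxylic acid | OC(=O)[C@@]1(C)O[C@H]1C | intermediate
32 | (2S,3S)-2,3-dimethyloxirane-2-carboxylic 2,4,6-trichlorobenzoic anhydride (not isolated) | O=C(OC(=O)[C@@]1(C)O[C@H]1C)c1c(Cl)cc(Cl)cc1Cl | intermediate
33 | [(3aS,4R,5R,6Z,10E,11aR)-5-(acetyloxy)-6,10-dimethyl-3-methylidene-2-oxo-2,3,3a,4,5,8,9,11a-octahydrocyclodeca[b]furan-4-yl] (2S,3S)-2,3-dimethyloxirane-2-carboxylate | C=C1C(=O)O[C@@H]2/C=C(\C)CC/C=C(/C)[C@@H](OC(C)=O)[C@H](OC(=O)[C@@]3(C)O[C@H]3C)[C@@H]12 | target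

**Count and risks**

Total steps: 21. Longest linear sequence: 15 steps (steps 3, 4, 5, 6, 7, 9, 10, 11, 12, 13, 14, 15, 16, 17, 21).

Steps most likely to fail:

1. Step 13 (key step). The organolithium stage may consume the allylic chloride (substitution, elimination or three-membered ring closure), or the C8 silyl group may migrate to the carbanion before CO2 is captured. Fallback, from 19 back to 23, keeps the same two bond formations but separates them and avoids the chloride. Mitsunobu inversion of 19 (4-nitrobenzoic acid, PPh3, DIAD) should give the C6-epimeric 4-nitrobenzoate F1. Methanolysis (K2CO3, MeOH) gives the C6-epimeric alcohol F2. Treatment with t-BuLi (3 equiv, −100 °C) and then CO2 gives the hydroxy acrylic acid F3, with no electrophile present during the organolithium stage. Mitsunobu lactonisation of F3 (PPh3, DIAD, THF, 0 °C) closes the O1–C6 bond by SN2 with inversion and gives 23.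

2. Step 14. The trans-lactone may hold the two alkene arms apart, so that the hindered isopropenyl group is not engaged and oligomers form, or the wrong alkene geometry may result. Fallback, from 18 back to 24, closes the ring before the lactone exists. Ring-closing metathesis of the open-chain bis-silyl ether 18 with the same catalyst should give the ten-membered carbocycle F4. Methanolysis with pyridinium p-toluenesulfonate gives the C6 alcohol F5. PPh3 and hexachloroacetone give the inverted chloride F6. The conditions of step 13 (t-BuLi, CO2, warming) then build the lactone on the ring and give 24.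

3. Step 9. Reagent and substrate control may be mismatched at the α-branched aldehyde, which would erode facial selectivity at C8, and the aldehyde may epimerise at C7 before it reacts. Fallback, from 12 back to 18, uses an auxiliary-controlled glycolate aldol. The dibutylboron enolate (Bu2BOTf, Et3N) of (4S)-4-benzyl-3-[(methoxymethoxy)acetyl]-1,3-oxazolidin-2-one F7 should add to 12 to give the syn glycolate aldol adduct F8. AlMe3 and MeNHOMe·HCl give the Weinreb amide F9. tBuMe2SiOTf and 2,6-lutidine give its silyl ether F10. MeMgBr gives the methyl ketone F11. Wittig methylenation (Ph3P=CH2, THF) gives 18.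

**Further compounds**

F1 | step 13 | 4-nitrobenzoate of the C6 epimer of 19 | C=CCC/C(C)=C/[C@H](OC(=O)c1ccc(cc1)[N+](=O)[O-])[C@H](C(I)=C)[C@@H](O[Si](C)(C)C(C)(C)C)[C@H](OCOC)C(C)=C
F2 | step 13 | C6 epimer of alcohol 19 | C=CCC/C(C)=C/[C@H](O)[C@H](C(I)=C)[C@@H](O[Si](C)(C)C(C)(C)C)[C@H](OCOC)C(C)=C
F3 | step 13 | hydroxy acrylic acid: F2 with CO2H in place of iodine | C=CCC/C(C)=C/[C@H](O)[C@H](C(=C)C(=O)O)[C@@H](O[Si](C)(C)C(C)(C)C)[C@H](OCOC)C(C)=C
F4 | step 14 | ten-membered carbocycle (1(10)Z,4E; 6α-OSiEt3, 7β-(1-iodoethenyl), 8α-OTBS, 9β-OMOM) | C=C(I)[C@H]1[C@H](O[Si](CC)(CC)CC)/C=C(\C)CC/C=C(/C)[C@@H](OCOC)[C@@H]1O[Si](C)(C)C(C)(C)C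
F5 | step 14 | C6 alcohol of F4 | C=C(I)[C@H]1[C@H](O)/C=C(\C)CC/C=C(/C)[C@@H](OCOC)[C@@H]1O[Si](C)(C)C(C)(C)C
F6 | step 14 | C6-inverted chloride of F5 | C=C(I)[C@H]1[C@@H](Cl)/C=C(\C)CC/C=C(/C)[C@@H](OCOC)[C@@H]1O[Si](C)(C)C(C)(C)C
F7 | step 9 | (4S)-4-benzyl-3-[(methoxymethoxy)acetyl]-1,3-oxazolidin-2-one | COCOCC(=O)N1[C@@H](Cc2ccccc2)COC1=O
F8 | step 9 | syn glycolate aldol adduct of 12 and F7 | C=CCC/C(C)=C/[C@@H](O[Si](CC)(CC)CC)[C@H](C(I)=C)[C@@H](O)[C@H](OCOC)C(=O)N1[C@@H](Cc2ccccc2)COC1=O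
F9 | step 9 | Weinreb amide from F8 | C=CCC/C(C)=C/[C@@H](O[Si](CC)(CC)CC)[C@H](C(I)=C)[C@@H](O)[C@H](OCOC)C(=O)N(C)OC
F10 | step 9 | tert-butyldimethylsilyl ether of F9 | C=CCC/C(C)=C/[C@@H](O[Si](CC)(CC)CC)[C@H](C(I)=C)[C@@H](O[Si](C)(C)C(C)(C)C)[C@H](OCOC)C(=O)N(C)OC
F11 | step 9 | methyl ketone from F10 | C=CCC/C(C)=C/[C@@H](O[Si](CC)(CC)CC)[C@H](C(I)=C)[C@@H](O[Si](C)(C)C(C)(C)C)[C@H](OCOC)C(C)=O
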